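**Assumption:** the target has no stereocentres (it is achiral), so no stereocontrol is needed; divarinol (5-propylresorcinol) is taken as the single cheap commercial starting material.

**Retrosynthetic overview**
1. Target 8 is cut at the depside ester C–O bond into acid 4 (A ring) and the C4–OH of divaric acid 2 (B ring); this bond is made last.
2. Acid 4 comes from 2 by exhaustive O-methylation and saponification, so both halves derive from one intermediate.
3. Acid 2 comes from divarinol 1 by ortho-carboxylation.
4. No carbocyclic ring is formed: both benzene rings come from 1. The only ring made is a temporary dioxaborinone in step 3, opened again on work-up.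

**Step 1**
Reactants: 1 divarinol (5-propylbenzene-1,3-diol)
Product: 2 divaric acid (2,4-dihydroxy-6-propylbenzoic acid)
Conditions: MeOMgOCO2Me (2 M in DMF, 4 equiv), 120 °C, N2 sweep, 3 h; then cold 2 M HCl, 0 °C
Reagents that add atoms: methyl magnesium carbonate, COC(=O)O[Mg]OC
Why: Kolbe–Schmitt-type carboxylation with Stiles' reagent, in which the magnesium phenoxide of 1 delivers CO2 to the ring carbon ortho to one OH and para to the other and the product is held as a magnesium salicylate chelate until cold acidification (the behaviour known for 5-alkylresorcinols such as olivetol).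

**Step 2**
Reactants: 2 divaric acid
Product: 4 2,4-dimethoxy-6-propylbenzoic acid, via methyl 2,4-dimethoxy-6-propylbenzoate 3 (not isolated)
Conditions: Me2SO4 (4 equiv), K2CO3 (4 equiv), acetone, rt → reflux, 16 h; evaporate; KOH (6 equiv), DMSO/H2O 4:1, 90 °C, 6 h; then HCl, 0 °C
Reagents that add atoms: dimethyl sulfate, COS(=O)(=O)OC; potassium hydroxide, [K+].[OH-] (one carboxyl O after acyl–oxygen cleavage)
Why: Williamson-type exhaustive methylation (carboxylate first, then both phenols including the chelated 2-OH at reflux) followed by BAc2 saponification of the hindered ester in KOH/aqueous DMSO, to which aryl methyl ethers are inert.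

**Step 3**
Reactants: 4 2,4-dimethoxy-6-propylbenzoic acid; 2 divaric acid
Product: 8 4-[(2,4-dimethoxy-6-propylbenzoyl)oxy]-2-hydroxy-6-propylbenzoic acid, via aroyl chloride 5 (not isolated), via hydroxy dioxaborinone 6 (not isolated), via aroylated dioxaborinone 7 (not isolated)
Conditions: (a) 4, (COCl)2 (1.3 equiv), cat. DMF, CH2Cl2, 0 °C → rt, evaporate; (b) 2, PhB(OH)2 (1.05 equiv), 4 Å MS, CH2Cl2/MeCN, 40 °C, 3 h; (c) add a to b, iPr2NEt (2.5 equiv), DMAP (10 mol%), 0 °C → rt, 12 h; (d) 1 M HCl, EtOAc, rt, 30 min; pH 7 buffer partition removes PhB(OH)2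
Reagents that add atoms: oxalyl chloride, O=C(Cl)C(=O)Cl (Cl of 5 only); phenylboronic acid, OB(O)c1ccccc1 (PhB of 6 and 7 only); no reagent atom remains in 8
Why: Proposed new method: transient boron-chelate masking for site-selective depside esterification, in which PhB(OH)2 condenses only with the salicylic acid motif of 2 (CO2H plus chelated ortho-OH) to give dioxaborinone 6, so that the carboxyl cannot form mixed anhydrides or oligomers and the C4 phenol is the sole nucleophile, which iPr2NEt deprotonates and the hindered electron-rich aroyl chloride 5 captures through its acylpyridinium/acylium form before mild aqueous acid hydrolyses the B–O bonds of 7 without touching the aryl ester; the closest known reaction types are DMAP-catalysed aroyl chloride esterification of phenols (Einhorn/Schotten–Baumann type) and transient boronic ester masking of diols in regioselective carbohydrate acylation, which has not been shown on salicylic acids in depside coupling.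

**Compound list**
1 | divarinol (5-propylbenzene-1,3-diol) | CCCc1cc(O)cc(O)c1 | starting material
2 | divaric acid (2,4-dihydroxy-6-propylbenzoic acid) | CCCc1cc(O)cc(O)c1C(=O)O | intermediate
3 | methyl 2,4-dimethoxy-6-propylbenzoate | CCCc1cc(OC)cc(OC)c1C(=O)OC | intermediate
4 | 2,4-dimethoxy-6-propylbenzoic acid | CCCc1cc(OC)cc(OC)c1C(=O)O | intermediate
5 | 2,4-dimethoxy-6-propylbenzoyl chloride | CCCc1cc(OC)cc(OC)c1C(=O)Cl | intermediate
6 | 7-hydroxy-2-phenyl-5-propyl-4H-1,3,2-benzodioxaborinin-4-one | CCCc1cc(O)cc2OB(c3ccccc3)OC(=O)c12 | intermediate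
7 | 4-oxo-2-phenyl-5-propyl-4H-1,3,2-benzodioxaborinin-7-yl 2,4-dimethoxy-6-propylbenzoate | CCCc1cc(OC(=O)c3c(CCC)cc(OC)cc3OC)cc2OB(c4ccccc4)OC(=O)c12 | intermediate
8 | 4-[(2,4-dimethoxy-6-propylbenzoyl)oxy]-2-hydroxy-6-propylbenzoic acid (CNP0398006.0) | CCCc1cc(OC(=O)c2c(CCC)cc(OC)cc2OC)cc(O)c1C(=O)O | target

**Total step count:** 3. **Longest linear sequence:** 3 (1 → 2 → 4 → 8).

**Steps most likely to fail**

Step 3 (proposed new step). Risks are incomplete chelation of 2 or premature B–O cleavage, which would free the CO2H and give mixed anhydrides or oligodepsides, and slow acylation by the di-ortho-substituted aroyl chloride. The fallback uses known chemistry and sets out from 2. The carboxyl group is benzylated chemoselectively (BnBr, KHCO3, DMF, rt) to benzyl 2,4-dihydroxy-6-propylbenzoate F1. Its non-chelated 4-OH is then esterified with aroyl chloride 5 (made from 4 as in step 3a; pyridine, cat. DMAP, CH2Cl2, 0 °C → rt) to benzyl 4-[(2,4-dimethoxy-6-propylbenzoyl)oxy]-2-hydroxy-6-propylbenzoate F2. Hydrogenolysis (H2 1 atm, 10% Pd/C, EtOAc, rt) cleaves the benzyl ester and comes back to the route at 8.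

Step 1. Risks are the regioisomeric 2,6-dihydroxy-4-propylbenzoic acid, incomplete conversion, and decarboxylation on work-up. The fallback sets out from 1 and brings in the carboxyl carbon as a formyl group. Vilsmeier–Haack reaction (POCl3, DMF, 0 °C → rt) gives N-[(2,4-dihydroxy-6-propylphenyl)methylidene]-N-methylmethanaminium chloride F3. Hydrolysis (aq. NaOAc, 60 °C) gives 2,4-dihydroxy-6-propylbenzaldehyde F4. Lindgren–Pinnick oxidation (NaClO2, NaH2PO4, sulfamic acid as hypochlorite scavenger, aq. dioxane, 0 °C) comes back to the route at 2.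

Step 2. Risks are incomplete methylation of the chelated 2-OH, slow hydrolysis of the di-ortho-substituted ester, and decarboxylation of 2 before O-alkylation. The fallback sets out from 1 and avoids the hindered ester altogether. Methylation (Me2SO4, K2CO3, acetone, reflux) gives 1,3-dimethoxy-5-propylbenzene F5. Vilsmeier–Haack formylation (POCl3, DMF, 0 → 60 °C) gives N-[(2,4-dimethoxy-6-propylphenyl)methylidene]-N-methylmethanaminium chloride F6, hydrolysed on aqueous work-up to 2,4-dimethoxy-6-propylbenzaldehyde F7. Pinnick oxidation (NaClO2, NaH2PO4, 2-methyl-2-butene, t-BuOH/H2O, rt) comes back to the route at 4.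

**Further compounds**
F1 | step 3 | benzyl 2,4-dihydroxy-6-propylbenzoate | CCCc1cc(O)cc(O)c1C(=O)OCc1ccccc1
F2 | step 3 | benzyl 4-[(2,4-dimethoxy-6-propylbenzoyl)oxy]-2-hydroxy-6-propylbenzoate | CCCc1cc(OC(=O)c2c(CCC)cc(OC)cc2OC)cc(O)c1C(=O)OCc1ccccc1
F3 | step 1 | N-[(2,4-dihydroxy-6-propylphenyl)methylidene]-N-methylmethanaminium chloride | CCCc1cc(O)cc(O)c1C=[N+](C)C.[Cl-]
F4 | step 1 | 2,4-dihydroxy-6-propylbenzaldehyde | CCCc1cc(O)cc(O)c1C=O
F5 | step 2 | 1,3-dimethoxy-5-propylbenzene | CCCc1cc(OC)cc(OC)c1
F6 | step 2 | N-[(2,4-dimethoxy-6-propylphenyl)methylidene]-N-methylmethanaminium chloride | CCCc1cc(OC)cc(OC)c1C=[N+](C)C.[Cl-]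
F7 | step 2 | 2,4-dimethoxy-6-propylbenzaldehyde | CCCc1cc(OC)cc(OC)c1C=O
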